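**Two forks.** In a one-step world a molecule of substrate has one fate. This flask forks twice, so follow one molecule and ask for its chances.

solid substrate 0.020 M; coupling partner 0.0400 M; time 3.0 h

    starting material + coupling partner → other mono adduct (k1 = 0.51 /M/s)
    coupling partner + other mono adduct → bis adduct (k2 = 0.15 /M/s)
    mono adduct → over-reaction product (k3 = 0.016 /s)
    starting material + coupling partner → mono adduct (k4 = 0.46 /M/s)
    coupling partner + mono adduct → bis adduct (k5 = 0.44 /M/s)
    solid substrate ⇌ starting material, rate k6*(cs6 - [starting material]) while solid is left; crystals form when [starting material] > cs6 (cs6 = 11 mM, k6 = 0.089 /s)

- at 3.0 h, what has stopped the reaction, if anything has (for what has run out or reacted, a solid counts together with what of it has only dissolved) (the coupling partner has run out first / all of the solid substrate has reacted / it is still moving)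
- amount of bis adduct at 3.0 h, in percent of the solid substrate charged
- amount of mono adduct if the flask were left three thousand times as long, in percent of the solid substrate charged

- as a solid, counted per litre of solution: solid substrate
- at the start none of the solid substrate is in solution
- what has only dissolved of solid substrate counts as not reacted
- the reaction counts as stopped when no species that holds the solid substrate changes by six tenths of a point or more over the second half of the time
- run time (flask): 3.0 h

**What matters.** Skip the solubility and the dissolution coefficient: they enter neither chance below. Skip the constant from other mono adduct to bis adduct too: that intermediate has one exit, so the constant moves when, not where. Dissolved starting material becomes mono adduct with chance 47.4 %, from 0.46 /M/s against 0.51 /M/s. Mono adduct then goes to over-reaction product with chance 0.016 /s over that plus 0.44 /M/s times [coupling partner]. So [coupling partner] needs care: the product of both chances is 22.6 % at the charged 0.0400 M but 37.2 % at 0.0100 M. Hold it at 0.0200 M: doubling the over-reaction constant gives 37.2 %, and doubling the constant to other mono adduct gives 20.1 %.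

**The number.** Take 0.0200 M as the typical [coupling partner], the level once each substrate molecule has taken one partner. The second chance is 64.5 %, so the loss share, the part of the charge ending as over-reaction product, is 30.6 %, and bis adduct is 69.4 %. Bis adduct takes two partners and over-reaction product one, so the charge needs 0.0339 M of coupling partner, less than the 0.0400 M supplied. So [coupling partner] ends near 0.00612 M, and solid substrate is the limiting reagent. Even there other mono adduct has a half-life of 12.6 min, far shorter than the 3.0 h run, so expect all solid substrate reacted. Mono adduct has a half-life of 0.722 min by over-reaction alone, so put its long-run amount at 0 %.

**The flask.** The forecast says all of the solid substrate has reacted, 70 % bis adduct and 0 % mono adduct, on the ground that “the over-reaction takes about 30% of the material while sparing coupling partner”, against my 69.4 %. In the flask, all of the solid substrate has reacted, with 70.2 % bis adduct and 0 % mono adduct. That flask keeps 15 % of its coupling partner. Now charge 0.10 M of coupling partner: the typical level becomes 0.0800 M, and the loss share falls to 14.8 %. That neighbour flask ends with 14.9 % over-reaction product.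

The numbers of this flask belong to no real substance; the result is computed.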